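## Structural features

Luteolin 3'-sulfate is a flavone: a benzene ring A fused at C4a–C8a to a 4-pyranone ring C, with a phenyl ring B attached to C2 through the C2–C1' single bond. Ring A carries oxygen at C5, C7 and C8a (O1), a phloroglucinol pattern, and the 5-hydroxyl is hydrogen-bonded to the C4 carbonyl. Ring B is a catechol whose 3'-oxygen is esterified as a hydrogen sulfate, while the neighbouring 4'-hydroxyl is free. There is no stereocentre, so none stand next to each other; the only stereochemical element met on the way is the geometry of an enol ether double bond, and it disappears into ring C. The fragile parts are the aryl sulfate monoester (lost by acid-catalysed solvolysis and incompatible with organolithium and acylating steps), the free phenols (easily oxidised and acylated) and the C2=C3 bond of the pyranone (open to reduction and to ring opening by strong base). The carbon skeleton is simple; the real difficulty is to put one sulfate on O3' and on none of the other three phenolic oxygens, above all not on the adjacent O4', and then to unmask the others without losing the sulfate. The key step uses ring A: C4a is ortho to O1 and ortho or para to the oxygens on C5 and C7, and the two carbons ortho to O1 are equivalent in a 3,5-dioxygenated phenoxy group, so an acyl carbon (C4) tethered through O1–C2=C3 can be joined to C4a to close ring C with no regiochemical question.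

## Logic of the disconnections

Atom numbers are those of the target flavone.

17 ⇒ 16. The O–H bonds at O5, O7 and O4' are traced back to O–benzyl bonds. The sulfate cannot be placed selectively on a tetraphenol, so the other three oxygens must stay masked until it is on, and the mask must leave under neutral conditions. The gain is that the selectivity problem is removed from the last step. The demand is a hydrogenolysis that spares the O–S bond and the C2=C3 bond.

16 ⇒ 14 + 15. The O3'–S bond is cut. The sulfate is the most fragile and the only ionisable group, so it is introduced as late as possible. Everything before 16 is then neutral, lipophilic and easy to purify. The forward step requires that 14 present O3'–H as its only free hydroxyl.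

14 ⇒ 13. The O3'–H bond is traced back to an O3'–allyl bond. O3' needs a mask that differs from benzyl, survives organolithium, carbonate and hydroxide bases and an acid anhydride, and leaves under neutral conditions. The gain is complete differentiation of the four oxygens in 13. The demand is an allyl transfer that touches neither benzyl ethers nor the pyranone.

13 ⇒ 11 (through 12). The C4–C4a bond is cut. It joins a carbonyl carbon to the most nucleophilic arene carbon of the molecule, so it is the natural place for an intramolecular acylation. Ring C is opened and the bicyclic core falls apart into two arenes linked by an enol ether. The forward step needs the carboxyl group cis to the aryloxy group (or a double bond that can equilibrate), activation mild enough for allyl and benzyl ethers, and ring A outcompeting ring B.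

11 ⇒ 10. The carboxyl O–H is traced back to the ethyl ester. The conjugate addition that makes the enol ether needs an ester; a carboxylate would switch the acceptor off. There is no skeletal gain, but the cut makes the next one possible. The demand is a hydrolysis that does not expel the aryloxy group from the β-carbon.

10 ⇒ 8 + 9. The O1–C2 bond is cut. This divides the molecule into two halves of similar size, a symmetrical phenol and an ynoate, and the polarity of the ynoate fixes the site of attack at the β-carbon. The gain is full convergence on one purchased and one short-sequence fragment. The demand is O-attack rather than C-attack of the ambident phenoxide; the alkene geometry need not be controlled.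

8 ⇒ 5 + 6 (through 7). The C3–C4 bond is cut between the alkyne carbon and the carboxyl carbon. An acetylide and a chloroformate are the obvious partners, and the carboxyl carbon comes from a one-carbon reagent. The demand is acetylide generation at low temperature in the presence of the allyl ether, and a single acylation.

5 ⇒ 3 + 4. The C2=C3 double bond is cut. The aldehyde carbon of 3 becomes C2 and the carbon of 4 becomes C3, with two bromine atoms that later leave to give the alkyne. The three-carbon bridge is thus reduced to an aromatic aldehyde. The forward olefination is neutral and undemanding.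

3 ⇒ 1 + 2. The O3'–allyl bond is cut. Compound 1 is sold with the benzyl group already on O4', so the hardest selectivity problem of the target, telling O3' from O4', is settled by the choice of starting material. The forward step is a simple alkylation of the one remaining phenol.

## Other disconnections considered

Alternative 1: The cut is the C4a–C8a bond of ring A, so that ring A is made by a polyketide-type closure rather than bought.
- Forward key step: the 4-hydroxy-2-pyranone A1 would be treated with magnesium dimethoxide A2, Mg(OMe)2. The methylene carbon between the pyranone and the side-chain ketone, held as a magnesium chelate, attacks the lactone carbonyl; the pyranone opens and enolisation gives the acylphloroglucinol A3 (a Claisen-type cyclisation). The β-methoxy enone of A3 could then close ring C by addition of an ortho hydroxyl and loss of the methoxy group.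
- In favour: ring A arrives with all three oxygens in place and unprotected, the base is mild, and the two ortho hydroxyls of A3 are equivalent.
- Against, here: ring A is the cheapest part of the target to buy. A1 must first be assembled over several steps by acylating a metallated pyranone fragment with a ring B fragment. The aldol mode of cyclisation competes with the Claisen mode. Ring C closure would give the flavone A4 with free 5- and 7-hydroxyls, which would have to be masked again before O3' could be freed from its methoxymethyl group and sulfated.
- Comparison: on structure, it builds a ring that the chosen plan takes ready-made from 9. On mechanism, it is the equal of the chosen plan in resting on well-understood carbonyl chemistry and in using the symmetry of ring A, and it is the better of the two in keeping acid away from the ring-forming step. On step economy, it is the poorer, being longer both before the key step and after it.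

Alternative 2: The cut runs through ring B, at C1'–C2' and C3'–C4', so that the catechol ring is built on a finished chromone.
- Forward key step: the 3-benzyloxy-2-pyranone A5, which carries the chromone on its C6, would react with the ketene acetal A6 in a Diels–Alder reaction of inverse electron demand. The nucleophilic methylene carbon bonds to C6 of the pyranone and the acetal carbon to C3. Decarboxylative cycloreversion and loss of a silanol aromatise the new ring, and desilylation on work-up would give A7.
- In favour: A7 is identical with 14. O3' is born free and is told apart from O4' by the polarity of the cycloaddition, not by a protecting group. The stretch after the key step would be two steps instead of three; on this point, and on the intrinsic 3'/4' differentiation, the alternative is the better plan.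
- Against, here: ring B is available as an inexpensive aldehyde that already carries both oxygens. A5 requires the complete benzylated chromone to be made first, so the problem of closing ring C is moved, not solved, and then a 2-pyranone to be grown on its C2 substituent. The key step is a cascade of three events that needs heat, its regiochemistry rests only on the polarisation of the pyranone, and the chromone C2=C3 bond is a competing electrophile for A6.
- Comparison: on structure, it spends its effort on the simplest ring. On mechanism, a pericyclic cascade stands against a single polar bond formation; both are defensible, the chosen one with closer analogy for this ring system. On step economy, it is one step shorter after the key step but several steps longer before it.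

Alternative 3: The cut takes ring A apart at four bonds, C8–C8a, C7–C8, C5–C6 and C4a–C5, leaving a 2-aryl-4-pyranone.
- Forward key step: irradiation of the diazo ketone A8 would trigger a Wolff rearrangement, in which the pyranone carbon migrates (forming C8–C8a) to give a vinylketene. A [2+2] cycloaddition with the siloxyalkyne A9 forms C7–C8 and C5–C6. The cyclobutenone opens in a four-electron electrocyclic step, the dienylketene closes in a six-electron step onto C5 of the pyranone (C4a–C5), and tautomerisation would give A10.
- In favour: four carbon–carbon bonds and a ring come from one operation, with regiochemistry set by the polarity of A9. O5 arrives free and chelated and O7 silylated, so ring A needs one protecting group and O5 none. On protecting-group economy for ring A the alternative is the better, and in bonds formed per step it is at least the equal.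
- Against, here: it builds from scratch the ring that 9 supplies. The preparation of A8 passes through an activated pyranone carboxylic acid and a diazoalkane acylation with its hazard. The photochemical step is harder to scale, and the 4-pyranone chromophore itself absorbs. A9 is moisture-sensitive. After the key step four operations would remain (allyl removal, sulfation, silyl removal, hydrogenolysis) against three.
- Comparison: on structure, the chosen plan uses the symmetry of a purchased ring A, whereas this one must create its substitution pattern. On mechanism, a photochemical pericyclic cascade is more elegant but less predictable on a heteroaromatic ketone than an acylation of an activated arene. On step economy, the chosen plan is shorter on both sides of the key step.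

Key step: step 6

Assumption: the target is drawn as the free hydrogen sulfate, so 16 and 17 are written in that neutral form; in the flask each would be handled as its sodium salt, and the free acid released only when wanted by brief cold cation exchange.

## Route

Step 1
Reactants: 1 4-(benzyloxy)-3-hydroxybenzaldehyde; 2 allyl bromide
Product: 3 3-(allyloxy)-4-(benzyloxy)benzaldehyde
Conditions: K2CO3, DMF, rt
Reagents that add atoms: allyl bromide, C=CCBr
Why: Williamson ether synthesis: the single phenol of 1 is deprotonated and alkylated by the primary allylic bromide in an SN2 reaction; the aldehyde and the benzyl ether are inert.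

Step 2
Reactants: 3 3-(allyloxy)-4-(benzyloxy)benzaldehyde; 4 carbon tetrabromide
Product: 5 2-(allyloxy)-1-(benzyloxy)-4-(2,2-dibromoethenyl)benzene
Conditions: CBr4, PPh3, CH2Cl2, 0 °C
Reagents that add atoms: carbon tetrabromide, BrC(Br)(Br)Br
Why: First stage of the Corey–Fuchs reaction: the ylide formed from PPh3 and CBr4 olefinates the aromatic aldehyde in a Wittig reaction; the conditions are neutral and cold, so both ethers are untouched.

Step 3
Reactants: 5 2-(allyloxy)-1-(benzyloxy)-4-(2,2-dibromoethenyl)benzene; 6 ethyl chloroformate
Product: 8 ethyl 3-[3-(allyloxy)-4-(benzyloxy)phenyl]prop-2-ynoate, via lithium arylacetylide 7 (not isolated)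
Conditions: n-BuLi (2.1 equiv), THF, −78 °C; then added to ClCO2Et (excess), −78 °C → rt
Reagents that add atoms: ethyl chloroformate, CCOC(=O)Cl
Why: Second stage of the Corey–Fuchs reaction: bromine–lithium exchange and 1,2-shift (Fritsch–Buttenberg–Wiechell) give the alkyne, held by the second equivalent of base as acetylide 7, which is C-acylated by the chloroformate; at −78 °C the allyl ether should not be metallated, and adding 7 to excess 6 should prevent a second addition.

Step 4
Reactants: 8 ethyl 3-[3-(allyloxy)-4-(benzyloxy)phenyl]prop-2-ynoate; 9 3,5-bis(benzyloxy)phenol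
Product: 10 ethyl (2Z)-3-[3-(allyloxy)-4-(benzyloxy)phenyl]-3-[3,5-bis(benzyloxy)phenoxy]prop-2-enoate
Conditions: Cs2CO3 (0.3 equiv), DMF, 70 °C
Reagents that add atoms: 3,5-bis(benzyloxy)phenol, Oc1cc(OCc2ccccc2)cc(OCc2ccccc2)c1
Why: Base-catalysed oxa-Michael addition of the phenoxide of 9 to the β-carbon of the ynoate, the site fixed by conjugation with the ester; anti protonation of the allenolate should favour the Z geometry (aryloxy cis to the ester), and any E-configured material is tolerable because the double bond equilibrates in step 6.

Step 5
Reactants: 10 ethyl (2Z)-3-[3-(allyloxy)-4-(benzyloxy)phenyl]-3-[3,5-bis(benzyloxy)phenoxy]prop-2-enoate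
Product: 11 (2Z)-3-[3-(allyloxy)-4-(benzyloxy)phenyl]-3-[3,5-bis(benzyloxy)phenoxy]prop-2-enoic acid
Conditions: LiOH·H2O, THF/MeOH/H2O, 40 °C; then cold 1 M HCl to pH 3
Reagents that add atoms: lithium hydroxide, [Li+].[OH-]
Why: Saponification by acyl–oxygen cleavage, in which the hydroxide oxygen becomes the carboxyl OH; the β-aryl and β-aryloxy groups make the alkene a poor Michael acceptor and the carboxylate, once formed, is inert to hydroxide, so the enol ether should survive; brief cold acidification limits its hydrolysis.

Step 6
Reactants: 11 (2Z)-3-[3-(allyloxy)-4-(benzyloxy)phenyl]-3-[3,5-bis(benzyloxy)phenoxy]prop-2-enoic acid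
Product: 13 2-[3-(allyloxy)-4-(benzyloxy)phenyl]-5,7-bis(benzyloxy)-4H-chromen-4-one, via mixed trifluoroacetic anhydride 12 (not isolated)
Conditions: (CF3CO)2O (2 equiv), CH2Cl2 (high dilution), 0 °C → rt; aq. NaHCO3 quench
Reagents that add atoms: none
Why: Trifluoroacetic anhydride converts 11 into the mixed anhydride 12; this, or the acylium ion derived from it (stabilised by the β-aryloxy oxygen), is attacked by the carbon ortho to the ether oxygen of the 3,5-bis(benzyloxy)phenoxy ring, and loss of a proton from the arenium ion restores ring A and gives the pyranone. The closest known reaction type is the acid-mediated intramolecular Friedel–Crafts acylation of β-aryloxycinnamic acids to flavones, run here with the anhydride activation used for electron-rich aryloxy acids. Ring C closes in a six-membered mode in which the arene carbon attacks the acyl carbon while the C=O bond stays outside the new ring (6-exo-trig at the mixed anhydride), forming C4–C4a. No stereocentre is formed. Chemoselectivity for ring A over ring B is needed and is secured because the attacked carbon is ortho to O1 and ortho and para to the two benzyloxy groups, whereas ring B could be reached only from the E geometry and only by closing a strained five-membered ring. Regioselectivity is not in question because the two carbons ortho to O1 are equivalent. Closure requires the Z geometry, and reversible protonation at the α-carbon of the push–pull enol ether by the trifluoroacetic acid released lets E-configured material rotate into the Z form, which is drained by cyclisation. The reagent is mild enough for the benzyl and allyl ethers, and dilution disfavours intermolecular acylation.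

Step 7
Reactants: 13 2-[3-(allyloxy)-4-(benzyloxy)phenyl]-5,7-bis(benzyloxy)-4H-chromen-4-one
Product: 14 5,7-bis(benzyloxy)-2-[4-(benzyloxy)-3-hydroxyphenyl]-4H-chromen-4-one
Conditions: Pd(PPh3)4 (5 mol %), morpholine, THF, rt
Reagents that add atoms: none
Why: Tsuji–Trost deallylation: zerovalent palladium ionises the allyl aryl ether to a π-allyl palladium complex and the phenoxide, and morpholine takes up the allyl group irreversibly; benzyl ethers and the flavone core do not react under these neutral conditions.

Step 8
Reactants: 14 5,7-bis(benzyloxy)-2-[4-(benzyloxy)-3-hydroxyphenyl]-4H-chromen-4-one; 15 sulfur trioxide–pyridine complex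
Product: 16 2-(benzyloxy)-5-[5,7-bis(benzyloxy)-4-oxo-4H-chromen-2-yl]phenyl hydrogen sulfate
Conditions: SO3·pyridine (5 equiv), pyridine, 50 °C; work-up at pH 8 (sodium salt)
Reagents that add atoms: sulfur trioxide–pyridine complex, O=S(=O)([O-])[n+]1ccccc1
Why: O-Sulfation of a phenol by transfer of SO3 from its pyridine complex; O3' is the only free hydroxyl of 14, so the site is fixed by the protecting-group pattern, and the basic medium and work-up protect the sulfate monoester.

Step 9
Reactants: 16 2-(benzyloxy)-5-[5,7-bis(benzyloxy)-4-oxo-4H-chromen-2-yl]phenyl hydrogen sulfate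
Product: 17 luteolin 3'-sulfate, 5-(5,7-dihydroxy-4-oxo-4H-chromen-2-yl)-2-hydroxyphenyl hydrogen sulfate
Conditions: H2 (1 atm), 10% Pd/C, THF/MeOH, rt
Reagents that add atoms: none
Why: Catalytic hydrogenolysis of the three benzyl aryl ethers; an aryl sulfate monoester anion is inert to hydrogen over palladium, and the C2=C3 bond, part of a vinylogous ester in an aromatic pyranone, should not be reduced at atmospheric pressure if the reaction is stopped after uptake of three equivalents.

## Compound list

1 | 4-(benzyloxy)-3-hydroxybenzaldehyde | O=Cc1ccc(OCc2ccccc2)c(O)c1 | starting material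
2 | allyl bromide (3-bromoprop-1-ene) | C=CCBr | starting material
3 | 3-(allyloxy)-4-(benzyloxy)benzaldehyde | O=Cc1ccc(OCc2ccccc2)c(OCC=C)c1 | intermediate
4 | carbon tetrabromide | BrC(Br)(Br)Br | starting material
5 | 2-(allyloxy)-1-(benzyloxy)-4-(2,2-dibromoethenyl)benzene | BrC(Br)=Cc1ccc(OCc2ccccc2)c(OCC=C)c1 | intermediate
6 | ethyl chloroformate | CCOC(=O)Cl | starting material
7 | lithium [3-(allyloxy)-4-(benzyloxy)phenyl]acetylide (not isolated) | [Li]C#Cc1ccc(OCc2ccccc2)c(OCC=C)c1 | intermediate
8 | ethyl 3-[3-(allyloxy)-4-(benzyloxy)phenyl]prop-2-ynoate | CCOC(=O)C#Cc1ccc(OCc2ccccc2)c(OCC=C)c1 | intermediate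
9 | 3,5-bis(benzyloxy)phenol | Oc1cc(OCc2ccccc2)cc(OCc2ccccc2)c1 | starting material
10 | ethyl (2Z)-3-[3-(allyloxy)-4-(benzyloxy)phenyl]-3-[3,5-bis(benzyloxy)phenoxy]prop-2-enoate | CCOC(=O)/C=C(\Oc1cc(OCc2ccccc2)cc(OCc2ccccc2)c1)c1ccc(OCc2ccccc2)c(OCC=C)c1 | intermediate
11 | (2Z)-3-[3-(allyloxy)-4-(benzyloxy)phenyl]-3-[3,5-bis(benzyloxy)phenoxy]prop-2-enoic acid | OC(=O)/C=C(\Oc1cc(OCc2ccccc2)cc(OCc2ccccc2)c1)c1ccc(OCc2ccccc2)c(OCC=C)c1 | intermediate
12 | (2Z)-3-[3-(allyloxy)-4-(benzyloxy)phenyl]-3-[3,5-bis(benzyloxy)phenoxy]prop-2-enoic trifluoroacetic anhydride (not isolated) | O=C(OC(=O)C(F)(F)F)/C=C(\Oc1cc(OCc2ccccc2)cc(OCc2ccccc2)c1)c1ccc(OCc2ccccc2)c(OCC=C)c1 | intermediate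
13 | 2-[3-(allyloxy)-4-(benzyloxy)phenyl]-5,7-bis(benzyloxy)-4H-chromen-4-one (3'-O-allyl-5,7,4'-tri-O-benzylluteolin) | C=CCOc1cc(-c2cc(=O)c3c(OCc4ccccc4)cc(OCc4ccccc4)cc3o2)ccc1OCc1ccccc1 | intermediate
14 | 5,7-bis(benzyloxy)-2-[4-(benzyloxy)-3-hydroxyphenyl]-4H-chromen-4-one (5,7,4'-tri-O-benzylluteolin) | O=c1cc(-c2ccc(OCc3ccccc3)c(O)c2)oc2cc(OCc3ccccc3)cc(OCc3ccccc3)c12 | intermediate
15 | sulfur trioxide–pyridine complex | O=S(=O)([O-])[n+]1ccccc1 | starting material
16 | 2-(benzyloxy)-5-[5,7-bis(benzyloxy)-4-oxo-4H-chromen-2-yl]phenyl hydrogen sulfate (5,7,4'-tri-O-benzylluteolin 3'-sulfate) | O=c1cc(-c2ccc(OCc3ccccc3)c(OS(=O)(=O)O)c2)oc2cc(OCc3ccccc3)cc(OCc3ccccc3)c12 | intermediate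
17 | luteolin 3'-sulfate | O=c1cc(-c2ccc(O)c(OS(=O)(=O)O)c2)oc2cc(O)cc(O)c12 | target

## Step count and least certain steps

Total: 9 steps. Longest linear sequence: 9 steps (1 → 17); 9 enters at step 4 as a purchased compound.

**Step 6 (key step).** The mixed anhydride of a vinylogous carbonic acid is a weak acylating agent, so closure may be slow. Intermolecular acylation or trifluoroacetylation of the very electron-rich ring A could then compete. More forcing acid would risk loss of benzyl groups, the one peri to the new carbonyl first.
Fallback: a Baker–Venkataraman assembly, which forms O1–C2 last instead of C4–C4a; it sets out from 3 and returns at 13. Pinnick oxidation of 3 (NaClO2, NaH2PO4, 2-methylbut-2-ene) would give 3-(allyloxy)-4-(benzyloxy)benzoic acid F1. Carbodiimide coupling (EDC, DMAP, CH2Cl2) with the catalogue ketone 1-[2,4-bis(benzyloxy)-6-hydroxyphenyl]ethan-1-one F2 would give the aryl ester 2-acetyl-3,5-bis(benzyloxy)phenyl 3-(allyloxy)-4-(benzyloxy)benzoate F3. KOH in pyridine would move the aroyl group to carbon and give the diketone 1-[3-(allyloxy)-4-(benzyloxy)phenyl]-3-[2,4-bis(benzyloxy)-6-hydroxyphenyl]propane-1,3-dione F4. Cyclodehydration with catalytic p-toluenesulfonic acid in warm toluene would then give 13.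

**Step 4.** The 3,4-dialkoxyphenyl group donates into the alkyne and lowers its electrophilicity, so the conjugate addition may be slow. Forcing it invites attack through carbon by the ambident phenoxide.
Fallback: a more electrophilic acceptor; it sets out from 5 and returns at 11, bypassing 8 and 10. Treatment of 5 with n-BuLi and then DMF would give 3-[3-(allyloxy)-4-(benzyloxy)phenyl]prop-2-ynal F5. Phenol 9 should add to this ynal at room temperature (K2CO3, MeCN) to give (2Z)-3-[3-(allyloxy)-4-(benzyloxy)phenyl]-3-[3,5-bis(benzyloxy)phenoxy]prop-2-enal F6. Pinnick oxidation with a large excess of 2-methylbut-2-ene as chlorine scavenger would give 11.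

**Step 5.** Hydroxide may add to the β-carbon and expel the aryloxy group, or the enol ether may hydrolyse during acidification, followed by decarboxylation.
Fallback: an ester that is cleaved without hydroxide; it sets out from 5 and returns at 11. Treatment of 5 with n-BuLi and then Boc2O would give tert-butyl 3-[3-(allyloxy)-4-(benzyloxy)phenyl]prop-2-ynoate F7. Addition of 9 as in step 4 would give tert-butyl (2Z)-3-[3-(allyloxy)-4-(benzyloxy)phenyl]-3-[3,5-bis(benzyloxy)phenoxy]prop-2-enoate F8. TMSOTf and 2,6-lutidine in CH2Cl2 at 0 °C, followed by aqueous work-up, would release 11 with the base present to take up the tert-butyl cation as the alkene.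

**Step 8.** The 3'-hydroxyl is flanked by the 4'-benzyloxy group, so sulfation may be incomplete. The amphiphilic sulfate salt may also lose its sulfate by solvolysis during purification.
Fallback: a protected sulfate; it sets out from 14 and returns at 16. 2,2,2-Trichloroethyl chlorosulfate F9 with Et3N and DMAP in THF would give the neutral, chromatographable diester 5,7-bis(benzyloxy)-2-[4-(benzyloxy)-3-{[(2,2,2-trichloroethoxy)sulfonyl]oxy}phenyl]-4H-chromen-4-one F10. Reductive removal of the trichloroethyl group with zinc dust and ammonium formate in MeOH would give 16.

## Further compounds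

F1 | step 6 | 3-(allyloxy)-4-(benzyloxy)benzoic acid | OC(=O)c1ccc(OCc2ccccc2)c(OCC=C)c1
F2 | step 6 | 1-[2,4-bis(benzyloxy)-6-hydroxyphenyl]ethan-1-one | CC(=O)c1c(O)cc(OCc2ccccc2)cc1OCc1ccccc1
F3 | step 6 | 2-acetyl-3,5-bis(benzyloxy)phenyl 3-(allyloxy)-4-(benzyloxy)benzoate | CC(=O)c1c(OC(=O)c2ccc(OCc3ccccc3)c(OCC=C)c2)cc(OCc2ccccc2)cc1OCc1ccccc1
F4 | step 6 | 1-[3-(allyloxy)-4-(benzyloxy)phenyl]-3-[2,4-bis(benzyloxy)-6-hydroxyphenyl]propane-1,3-dione | O=C(CC(=O)c1c(O)cc(OCc2ccccc2)cc1OCc1ccccc1)c1ccc(OCc2ccccc2)c(OCC=C)c1
F5 | step 4 | 3-[3-(allyloxy)-4-(benzyloxy)phenyl]prop-2-ynal | O=CC#Cc1ccc(OCc2ccccc2)c(OCC=C)c1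
F6 | step 4 | (2Z)-3-[3-(allyloxy)-4-(benzyloxy)phenyl]-3-[3,5-bis(benzyloxy)phenoxy]prop-2-enal | O=C/C=C(\Oc1cc(OCc2ccccc2)cc(OCc2ccccc2)c1)c1ccc(OCc2ccccc2)c(OCC=C)c1
F7 | step 5 | tert-butyl 3-[3-(allyloxy)-4-(benzyloxy)phenyl]prop-2-ynoate | CC(C)(C)OC(=O)C#Cc1ccc(OCc2ccccc2)c(OCC=C)c1
F8 | step 5 | tert-butyl (2Z)-3-[3-(allyloxy)-4-(benzyloxy)phenyl]-3-[3,5-bis(benzyloxy)phenoxy]prop-2-enoate | CC(C)(C)OC(=O)/C=C(\Oc1cc(OCc2ccccc2)cc(OCc2ccccc2)c1)c1ccc(OCc2ccccc2)c(OCC=C)c1
F9 | step 8 | 2,2,2-trichloroethyl chlorosulfate | ClS(=O)(=O)OCC(Cl)(Cl)Cl
F10 | step 8 | 5,7-bis(benzyloxy)-2-[4-(benzyloxy)-3-{[(2,2,2-trichloroethoxy)sulfonyl]oxy}phenyl]-4H-chromen-4-one | O=c1cc(-c2ccc(OCc3ccccc3)c(OS(=O)(=O)OCC(Cl)(Cl)Cl)c2)oc2cc(OCc3ccccc3)cc(OCc3ccccc3)c12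
A1 | alternative 1 | 6-[(3E)-4-[4-(benzyloxy)-3-(methoxymethoxy)phenyl]-4-methoxy-2-oxobut-3-en-1-yl]-4-hydroxy-2H-pyran-2-one | CO/C(=C/C(=O)Cc1cc(O)cc(=O)o1)c1ccc(OCc2ccccc2)c(OCOC)c1
A2 | alternative 1 | magnesium dimethoxide, Mg(OMe)2 | CO[Mg]OC
A3 | alternative 1 | (2E)-3-[4-(benzyloxy)-3-(methoxymethoxy)phenyl]-3-methoxy-1-(2,4,6-trihydroxyphenyl)prop-2-en-1-one | CO/C(=C/C(=O)c1c(O)cc(O)cc1O)c1ccc(OCc2ccccc2)c(OCOC)c1
A4 | alternative 1 | 2-[4-(benzyloxy)-3-(methoxymethoxy)phenyl]-5,7-dihydroxy-4H-chromen-4-one | COCOc1cc(-c2cc(=O)c3c(O)cc(O)cc3o2)ccc1OCc1ccccc1
A5 | alternative 2 | 5,7-bis(benzyloxy)-2-[5-(benzyloxy)-6-oxo-6H-pyran-2-yl]-4H-chromen-4-one | O=c1cc(-c2ccc(OCc3ccccc3)c(=O)o2)oc2cc(OCc3ccccc3)cc(OCc3ccccc3)c12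
A6 | alternative 2 | 1,1-bis(trimethylsilyloxy)ethene | C=C(O[Si](C)(C)C)O[Si](C)(C)C
A7 | alternative 2 | 5,7-bis(benzyloxy)-2-[4-(benzyloxy)-3-hydroxyphenyl]-4H-chromen-4-one (identical with 14) | O=c1cc(-c2ccc(OCc3ccccc3)c(O)c2)oc2cc(OCc3ccccc3)cc(OCc3ccccc3)c12
A8 | alternative 3 | 2-[3-(allyloxy)-4-(benzyloxy)phenyl]-6-(diazoacetyl)-4H-pyran-4-one | C=CCOc1cc(-c2cc(=O)cc(C(=O)C=[N+]=[N-])o2)ccc1OCc1ccccc1
A9 | alternative 3 | (triisopropylsilyloxy)ethyne | C#CO[Si](C(C)C)(C(C)C)C(C)C
A10 | alternative 3 | 2-[3-(allyloxy)-4-(benzyloxy)phenyl]-5-hydroxy-7-[(triisopropylsilyl)oxy]-4H-chromen-4-one | C=CCOc1cc(-c2cc(=O)c3c(O)cc(O[Si](C(C)C)(C(C)C)C(C)C)cc3o2)ccc1OCc1ccccc1
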